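**Retrosynthetic overview**
- The benzoylacetyl chain is cut last. Its CH2–C(=O)Ph bond comes from a Baker–Venkataraman O→C benzoyl shift of the C5–O benzoate of a chromenyl methyl ketone, which in turn comes from the free phenol and benzoyl chloride.
- Key disconnection: the pyran ring of the chromenyl methyl ketone is cut at C4–C4a and O1–C2. This gives 2',4'-dihydroxy-6'-methoxyacetophenone and 3-methylbut-2-enal, joined in the forward sense by one Knoevenagel/oxa-6π cascade (formal [3+3]).
- Enabling feature (acetophenone numbering): O4–H is para to the acetyl group (a vinylogous acid) and the ring CH at C3 lies between O2 and O4. O2–H is held in a six-membered hydrogen-bonded chelate ring with the acetyl C=O, so the quinone methide forms on O4 across C3.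
- Ring order: the benzene and phenyl rings are bought; the pyran ring is the only ring made. It is made first, with the side chain still at acetyl level, because a 1,3-dicarbonyl CH2 would itself condense with the enal.

Key step: step 1

Remark: the 1,3-diketone of the target is drawn in the diketo form; it should exist mainly as the hydrogen-bonded enol, which is the same compound.

**Route**

Step 1
Reactants: 1 2',4'-dihydroxy-6'-methoxyacetophenone; 2 3-methylbut-2-enal
Product: 4 chromenyl methyl ketone 1-(5-hydroxy-7-methoxy-2,2-dimethyl-2H-chromen-6-yl)ethan-1-one, via o-quinone methide 3 (not isolated)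
Conditions: ethylenediammonium diacetate (EDDA, 20 mol %), xylene, 140 °C
Reagents that add atoms: none
Why: EDDA converts 2 into an iminium ion that is attacked by C3 of 1 (Knoevenagel-type C-alkylation ortho to the vinylogous acid O4–H), and loss of the amine gives the o-quinone methide 3, a 1-oxatriene with the C4 carbonyl and the dienyl chain s-cis. The closest known reaction type is the amine-mediated formal [3+3] chromenylation of resorcinols and 2,4-dihydroxyaryl ketones with enals. The pyran ring closes by thermal disrotatory oxa-6π electrocyclization of 3, which forms the O–CMe2 bond and restores the aromatic ring. No stereocentre is created, because the new sp3 carbon bears two methyl groups. The step needs site selectivity (C3, not C5) and closure through O4 (not O2): C3 is the only ring CH flanked by two hydroxyls, and O2–H is held in the six-membered chelate with the acetyl C=O, so the quinone methide should form on O4 and the chelate should survive into 4. A second annulation cannot occur because the remaining hydroxyl of 4 has no free ortho carbon, and the acetyl-level side chain has no 1,3-dicarbonyl CH2 to compete for 2.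

Step 2
Reactants: 4 chromenyl methyl ketone 1-(5-hydroxy-7-methoxy-2,2-dimethyl-2H-chromen-6-yl)ethan-1-one; 5 benzoyl chloride
Product: 6 6-acetyl-7-methoxy-2,2-dimethyl-2H-chromen-5-yl benzoate
Conditions: Et3N (2 equiv), DMAP (10 mol %), CH2Cl2, 0 to 25 °C
Reagents that add atoms: none
Why: DMAP-catalysed O-acylation (nucleophilic catalysis through the N-benzoylpyridinium ion) should esterify the only hydroxyl, even though it is hydrogen-bonded; the chromene alkene, the aryl ether and the ketone are inert under these conditions, and no stereocentre is formed.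

Step 3
Reactants: 6 6-acetyl-7-methoxy-2,2-dimethyl-2H-chromen-5-yl benzoate
Product: 7 target 1-(5-hydroxy-7-methoxy-2,2-dimethyl-2H-chromen-6-yl)-3-phenylpropane-1,3-dione
Conditions: KOtBu (2.5 equiv), THF, 0 to 25 °C; then AcOH, 0 °C
Reagents that add atoms: none
Why: Baker–Venkataraman rearrangement: the potassium enolate of the methyl ketone attacks the neighbouring ester carbonyl through a six-membered cyclic alkoxide, which collapses to the phenoxide and the stabilised 1,3-diketonate; this releases exactly the C5 hydroxyl. Cold, weakly acidic work-up should avoid cyclodehydration to the flavone, and no stereocentre is formed.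

**Compound list**
1 | 2',4'-dihydroxy-6'-methoxyacetophenone, 1-(2,4-dihydroxy-6-methoxyphenyl)ethan-1-one | CC(=O)c1c(O)cc(O)cc1OC | starting material
2 | 3-methylbut-2-enal | CC(C)=CC=O | starting material
3 | (2Z)-4-acetyl-3-hydroxy-5-methoxy-2-(3-methylbut-2-en-1-ylidene)cyclohexa-3,5-dien-1-one (o-quinone methide) | O=C1C=C(OC)C(C(C)=O)=C(O)/C1=C/C=C(C)C | intermediate
4 | 1-(5-hydroxy-7-methoxy-2,2-dimethyl-2H-chromen-6-yl)ethan-1-one | COc1cc2c(c(O)c1C(C)=O)C=CC(C)(C)O2 | intermediate
5 | benzoyl chloride | O=C(Cl)c1ccccc1 | starting material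
6 | 6-acetyl-7-methoxy-2,2-dimethyl-2H-chromen-5-yl benzoate | COc1cc2c(c(OC(=O)c3ccccc3)c1C(C)=O)C=CC(C)(C)O2 | intermediate
7 | 1-(5-hydroxy-7-methoxy-2,2-dimethyl-2H-chromen-6-yl)-3-phenylpropane-1,3-dione | COc1cc2c(c(O)c1C(=O)CC(=O)c1ccccc1)C=CC(C)(C)O2 | target

Total step count: 3
Longest linear sequence: 3 steps (1 → 4 → 6 → 7)

**Steps most likely to fail**

Step 1. Part of the C-alkylation may leak to C5 (the carbon between O4 and the methoxy group), or the electrocyclization may run through O2 once the hydrogen bond is loosened at 140 °C, giving isomeric chromenes that are hard to separate; the enal may also oligomerize. The fallback enforces the regiochemistry by symmetry; it sets out from 2 and comes back at 4. The symmetric phenol 1-(4-hydroxy-2,6-dimethoxyphenyl)ethan-1-one F1, which has one hydroxyl and two equivalent ortho carbons, would be condensed with 2 under the EDDA conditions. The o-quinone methide (2Z)-4-acetyl-3,5-dimethoxy-2-(3-methylbut-2-en-1-ylidene)cyclohexa-3,5-dien-1-one F2 can then close to only one chromene, 1-(5,7-dimethoxy-2,2-dimethyl-2H-chromen-6-yl)ethan-1-one F3. Chelation-controlled mono-demethylation with MgI2·OEt2 (or BCl3 at −78 °C) should then cleave the more crowded C5 methoxy group, which is flanked by the acetyl group and C4a, and give 4.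

Step 3. The base may cleave the hindered aryl ester (loss of the benzoyl group back to the phenol) faster than the twisted acetyl group is enolized, and the product may cyclodehydrate to the flavone if the work-up turns acidic. The fallback builds the C–C bond by aldol addition and then adjusts the oxidation level; it sets out from 4 and comes back at 7.
- 4 would be silylated (tert-butyldimethylsilyl triflate, 2,6-lutidine) to the silyl ether 1-{5-[(tert-butyldimethylsilyl)oxy]-7-methoxy-2,2-dimethyl-2H-chromen-6-yl}ethan-1-one F5.
- Deprotonation with LiN(iPr)2 in THF at −78 °C would give the lithium enolate lithium 1-{5-[(tert-butyldimethylsilyl)oxy]-7-methoxy-2,2-dimethyl-2H-chromen-6-yl}ethen-1-olate F6.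
- Addition to benzaldehyde would give the racemic aldol 1-{5-[(tert-butyldimethylsilyl)oxy]-7-methoxy-2,2-dimethyl-2H-chromen-6-yl}-3-hydroxy-3-phenylpropan-1-one F7, whose carbinol stereocentre is removed in the next operation.
- Dess–Martin periodinane would oxidize it to the silylated diketone 1-{5-[(tert-butyldimethylsilyl)oxy]-7-methoxy-2,2-dimethyl-2H-chromen-6-yl}-3-phenylpropane-1,3-dione F8.
- Bu4NF buffered with AcOH (THF, 0 °C) would remove the silyl group and give 7.

Step 2. Acylation of the hydrogen-bonded, doubly flanked C5 hydroxyl may stall, or premature acyl transfer followed by a second benzoylation may give over-acylated material. The fallback avoids the ester altogether; it sets out from 4 and comes back at 7. 4 would be converted with LiN(SiMe3)2 (3 equiv, THF, −78 °C) into the dilithium phenoxide–enolate dilithium 6-(1-oxidoethenyl)-7-methoxy-2,2-dimethyl-2H-chromen-5-olate F4. This is C-benzoylated by 5 (1 equiv), and protonation with AcOH at 0 °C should give 7 directly.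

**Further compounds**
F1 | step 1 | 1-(4-hydroxy-2,6-dimethoxyphenyl)ethan-1-one | CC(=O)c1c(OC)cc(O)cc1OC
F2 | step 1 | (2Z)-4-acetyl-3,5-dimethoxy-2-(3-methylbut-2-en-1-ylidene)cyclohexa-3,5-dien-1-one | O=C1C=C(OC)C(C(C)=O)=C(OC)/C1=C/C=C(C)C
F3 | step 1 | 1-(5,7-dimethoxy-2,2-dimethyl-2H-chromen-6-yl)ethan-1-one | COc1cc2c(c(OC)c1C(C)=O)C=CC(C)(C)O2
F4 | step 2 | dilithium 6-(1-oxidoethenyl)-7-methoxy-2,2-dimethyl-2H-chromen-5-olate | [Li+].[Li+].C=C([O-])c1c([O-])c2C=CC(C)(C)Oc2cc1OC
F5 | step 3 | 1-{5-[(tert-butyldimethylsilyl)oxy]-7-methoxy-2,2-dimethyl-2H-chromen-6-yl}ethan-1-one | COc1cc2c(c(O[Si](C)(C)C(C)(C)C)c1C(C)=O)C=CC(C)(C)O2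
F6 | step 3 | lithium 1-{5-[(tert-butyldimethylsilyl)oxy]-7-methoxy-2,2-dimethyl-2H-chromen-6-yl}ethen-1-olate | [Li+].C=C([O-])c1c(O[Si](C)(C)C(C)(C)C)c2C=CC(C)(C)Oc2cc1OC
F7 | step 3 | racemic 1-{5-[(tert-butyldimethylsilyl)oxy]-7-methoxy-2,2-dimethyl-2H-chromen-6-yl}-3-hydroxy-3-phenylpropan-1-one | COc1cc2c(c(O[Si](C)(C)C(C)(C)C)c1C(=O)CC(O)c1ccccc1)C=CC(C)(C)O2
F8 | step 3 | 1-{5-[(tert-butyldimethylsilyl)oxy]-7-methoxy-2,2-dimethyl-2H-chromen-6-yl}-3-phenylpropane-1,3-dione | COc1cc2c(c(O[Si](C)(C)C(C)(C)C)c1C(=O)CC(=O)c1ccccc1)C=CC(C)(C)O2
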